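Assumption: the target has no stereocentres (achiral), so no configuration has to be set; xanthone numbering (C1–C8, C9 = carbonyl, O10) is used throughout.

**Retrosynthetic overview**
1. Target 21 ⇒ pyranoxanthone 18 by inserting O into the C9–C8a bond (boron-templated Baeyer–Villiger ring expansion, 6 → 7).
2. 18 ⇒ norathyriol 12 through tri-ether 16 (two aromatic Claisen shifts place both prenyl groups, a propargyl Claisen cascade builds the pyran).
3. 12 ⇒ phloroglucinol 10 + 2,4,5-trihydroxybenzoic acid 5 (Grover–Shah–Shah condensation builds the γ-pyrone ring).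
4. 10 ⇐ resorcinol (meta C–H borylation/oxidation); 5 ⇐ 1,4-benzoquinone + CO2 (Thiele–Winter, Kolbe–Schmitt).
5. Ring order: two purchased benzene rings → γ-pyrone (step 5) → 2H-pyran (step 9) → dioxepinone by ring expansion (step 10).

**Route**

Step 1
Reactants: 1 1,4-benzoquinone
Product: 2 benzene-1,2,4-triyl triacetate
Conditions: Ac2O, H2SO4 (cat.), 40–50 °C
Reagents that add atoms: acetic anhydride, CC(=O)OC(C)=O
Why: Thiele–Winter acetoxylation, i.e. acid-catalysed conjugate addition of acetic anhydride to the quinone, enolisation and O-acetylation, gives the 1,2,4-trioxygenated ring.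

Step 2
Reactants: 2 benzene-1,2,4-triyl triacetate; 3 carbon dioxide
Product: 5 2,4,5-trihydroxybenzoic acid, via benzene-1,2,4-triol 4 (not isolated)
Conditions: KHCO3 (aq), CO2 (1 atm), 100 °C, air excluded; then HCl
Reagents that add atoms: none
Why: Bicarbonate hydrolyses the aryl acetates and the triol then undergoes Kolbe–Schmitt carboxylation at the resorcinol-type position (ortho to one OH, para to another).

Step 3
Reactants: 6 resorcinol
Product: 7 1,3-bis(tert-butyldimethylsilyloxy)benzene
Conditions: TBSCl, imidazole, DMF, rt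
Reagents that add atoms: tert-butyldimethylsilyl chloride, CC(C)(C)[Si](C)(C)Cl
Why: Standard phenol silylation; the bulky silyl ethers set up steric control for the next step.

Step 4
Reactants: 7 1,3-bis(tert-butyldimethylsilyloxy)benzene
Product: 10 phloroglucinol, via aryl pinacol boronate 8 (not isolated), via 3,5-bis(TBSO)phenol 9 (not isolated)
Conditions: [Ir(OMe)(cod)]2 (1.5 mol%), dtbpy (3 mol%), B2pin2 (0.55 equiv), THF, 80 °C; then Oxone, acetone/H2O, rt; then KHF2, MeOH, rt
Reagents that add atoms: Oxone (potassium peroxymonosulfate), [K+].[O-]S(=O)(=O)OO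
Why: Sterically controlled Ir-catalysed C–H borylation hits C5, the only C–H not ortho to an OTBS group, and one-pot boronate oxidation and fluoride desilylation give the symmetric triol.

Step 5
Reactants: 5 2,4,5-trihydroxybenzoic acid; 10 phloroglucinol
Product: 12 norathyriol (1,3,6,7-tetrahydroxy-9H-xanthen-9-one), via hexahydroxybenzophenone 11 (not isolated)
Conditions: Eaton's reagent (P2O5/MeSO3H), 80 °C
Reagents that add atoms: none
Why: Grover–Shah–Shah xanthone synthesis (Friedel–Crafts acylation of phloroglucinol, then cyclodehydration of the 2,2'-dihydroxybenzophenone); the symmetry of 10 allows only one xanthone.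

Step 6
Reactants: 12 norathyriol; 13 3-chloro-3-methylbut-1-yne
Product: 14 1,7-dihydroxy-3,6-bis[(2-methylbut-3-yn-2-yl)oxy]-9H-xanthen-9-one
Conditions: 13 (2.1 equiv), DBU (2.2 equiv), CuCl2 (1 mol%), MeCN/DMF, 0 °C, Ar
Reagents that add atoms: none
Why: Cu-catalysed propargylic etherification; the two OH groups para to the carbonyl (3-OH, 6-OH) are the most acidic and are alkylated first, 7-OH is less acidic and 1-OH is chelated.

Step 7
Reactants: 14 bis(propargyl) ether
Product: 15 1,7-dihydroxy-3,6-bis[(2-methylbut-3-en-2-yl)oxy]-9H-xanthen-9-one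
Conditions: H2 (1 atm), Lindlar catalyst, quinoline, EtOAc, rt
Reagents that add atoms: none
Why: Lindlar semihydrogenation of the two terminal alkynes gives the 1,1-dimethylallyl ethers needed for Claisen delivery of normal prenyl groups.

Step 8
Reactants: 15 bis(1,1-dimethylallyl) ether; 13 3-chloro-3-methylbut-1-yne
Product: 16 1-hydroxy-3,6-bis[(2-methylbut-3-en-2-yl)oxy]-7-[(2-methylbut-3-yn-2-yl)oxy]-9H-xanthen-9-one
Conditions: 13 (1.3 equiv), DBU, CuCl2 (1 mol%), MeCN, 0 °C
Reagents that add atoms: none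
Why: Same Cu-catalysed etherification; only 7-OH reacts because 1-OH is locked in the hydrogen bond to the carbonyl.

Step 9
Reactants: 16 tri-ether
Product: 18 pyranoxanthone (1,3,6-trihydroxy-4,5-diprenyl-9H-xanthen-9-one with a 2,2-dimethyl-2H-pyran fused at C7–O and C8), via diprenyl propargyl ether 17 (not isolated)
Conditions: PhNEt2, 160 °C, Ar, sealed tube
Reagents that add atoms: none
Why: Two aromatic Claisen rearrangements put prenyl on C4 (γ-pyrone bond fixation with free chelated 1-OH favours C4 over C2) and on C5 (C7 is blocked), then the propargyl ether undergoes Claisen shift, 1,5-H shift and oxa-6π closure onto C8, the only free ortho position.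

Step 10
Reactants: 18 pyranoxanthone
Product: 21 CNP0263700.0 (target depsidone), via boron chelate 19 (not isolated), via cyclic peroxyborate 20 (not isolated)
Conditions: B(OCH2CF3)3 (1.2 equiv), CH2Cl2, rt; then urea·H2O2 (1.5 equiv), 0 °C → rt; pH 7 buffer work-up
Reagents that add atoms: urea–hydrogen peroxide, NC(N)=O.OO
Why: Proposed new method: the peri 1-OH/C9=O pair binds boron as a six-membered chelate, which makes the otherwise inert vinylogous-ester carbonyl xanthylium-like and leaves exchangeable alkoxides on boron; H2O2 exchanges onto boron and its distal oxygen adds to C9, giving a bicyclo[3.2.1]-type peroxyborate Criegee adduct whose O–O bond is held on the ring-B side, so only the exocyclic C9–C8a bond (ring A) is antiperiplanar to it; 1,2-aryl shift of ring A to oxygen with loss of B–O inserts O between C9 and C8a (6 → 7 ring expansion) and hydrolysis frees the 1-OH; the boron-bound peroxide is a nucleophilic, intramolecularly delivered oxidant, so the prenyl and chromene C=C bonds should not be epoxidised; closest known reactions are the Lewis-acid-promoted Baeyer–Villiger oxidation with H2O2 (BF3·OEt2/H2O2) and the boric acid/H2O2 Dakin oxidation; no stereocentre is formed.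

**Compound list**
1 | 1,4-benzoquinone | O=C1C=CC(=O)C=C1 | starting material
2 | benzene-1,2,4-triyl triacetate | CC(=O)Oc1ccc(OC(C)=O)c(OC(C)=O)c1 | intermediate
3 | carbon dioxide | O=C=O | starting material
4 | benzene-1,2,4-triol | Oc1ccc(O)c(O)c1 | intermediate
5 | 2,4,5-trihydroxybenzoic acid | OC(=O)c1cc(O)c(O)cc1O | intermediate
6 | resorcinol | Oc1cccc(O)c1 | starting material
7 | 1,3-bis(tert-butyldimethylsilyloxy)benzene | CC(C)(C)[Si](C)(C)Oc1cccc(O[Si](C)(C)C(C)(C)C)c1 | intermediate
8 | 2-[3,5-bis(tert-butyldimethylsilyloxy)phenyl]-4,4,5,5-tetramethyl-1,3,2-dioxaborolane | CC(C)(C)[Si](C)(C)Oc1cc(cc(O[Si](C)(C)C(C)(C)C)c1)B2OC(C)(C)C(C)(C)O2 | intermediate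
9 | 3,5-bis(tert-butyldimethylsilyloxy)phenol | CC(C)(C)[Si](C)(C)Oc1cc(O)cc(O[Si](C)(C)C(C)(C)C)c1 | intermediate
10 | phloroglucinol (benzene-1,3,5-triol) | Oc1cc(O)cc(O)c1 | intermediate
11 | (2,4,5-trihydroxyphenyl)(2,4,6-trihydroxyphenyl)methanone | O=C(c1cc(O)c(O)cc1O)c1c(O)cc(O)cc1O | intermediate
12 | norathyriol (1,3,6,7-tetrahydroxy-9H-xanthen-9-one) | O=C1c2cc(O)c(O)cc2Oc2cc(O)cc(O)c12 | intermediate
13 | 3-chloro-3-methylbut-1-yne | CC(C)(Cl)C#C | starting material
14 | 1,7-dihydroxy-3,6-bis[(2-methylbut-3-yn-2-yl)oxy]-9H-xanthen-9-one | O=C1c2cc(O)c(OC(C)(C)C#C)cc2Oc2cc(OC(C)(C)C#C)cc(O)c12 | intermediate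
15 | 1,7-dihydroxy-3,6-bis[(2-methylbut-3-en-2-yl)oxy]-9H-xanthen-9-one | O=C1c2cc(O)c(OC(C)(C)C=C)cc2Oc2cc(OC(C)(C)C=C)cc(O)c12 | intermediate
16 | 1-hydroxy-3,6-bis[(2-methylbut-3-en-2-yl)oxy]-7-[(2-methylbut-3-yn-2-yl)oxy]-9H-xanthen-9-one | O=C1c2cc(OC(C)(C)C#C)c(OC(C)(C)C=C)cc2Oc2cc(OC(C)(C)C=C)cc(O)c12 | intermediate
17 | 1,3,6-trihydroxy-4,5-bis(3-methylbut-2-en-1-yl)-7-[(2-methylbut-3-yn-2-yl)oxy]-9H-xanthen-9-one | O=C1c2cc(OC(C)(C)C#C)c(O)c(CC=C(C)C)c2Oc2c(CC=C(C)C)c(O)cc(O)c12 | intermediate
18 | pyranoxanthone: 1,3,6-trihydroxy-4,5-bis(3-methylbut-2-en-1-yl)-9H-xanthen-9-one with a 2,2-dimethyl-2H-pyran ring fused at C7 (ring O) and C8 (CH=CH) | O=C1c2c3C=CC(C)(C)Oc3c(O)c(CC=C(C)C)c2Oc2c(CC=C(C)C)c(O)cc(O)c12 | intermediate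
19 | boron chelate of 18: 1-O-B(OCH2CF3)2 borate, carbonyl oxygen datively bound to boron (dative bond not drawn) | O=C1c2c3C=CC(C)(C)Oc3c(O)c(CC=C(C)C)c2Oc2c(CC=C(C)C)c(O)cc(OB(OCC(F)(F)F)OCC(F)(F)F)c12 | intermediate
20 | cyclic peroxyborate (Criegee-type adduct): C9 carries OH and an O–O–B(OCH2CF3)–O bridge to C1 (dative O→B bond not drawn) | OC12OOB(OCC(F)(F)F)Oc3cc(O)c(CC=C(C)C)c(Oc4c(CC=C(C)C)c(O)c5OC(C)(C)C=Cc5c41)c32 | intermediate
21 | CNP0263700.0: depsidone obtained from 18 by O-insertion between C9 and C8a (lactone C=O on the 1,3-dihydroxy-4-prenyl ring, lactone O on the pyran-fused ring) | CC(C)=CCc1c(O)c2c(c3c1Oc1c(CC=C(C)C)c(O)cc(O)c1C(=O)O3)C=CC(C)(C)O2 | target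

**Step count**
Total steps: 10. Longest linear sequence: 8 (steps 3, 4, 5, 6, 7, 8, 9, 10; the branch 1, 2, 5–10 is equally long).

**Three steps most likely to fail**

Step 10 (the proposed boron-templated Baeyer–Villiger ring expansion). This transformation has not been demonstrated on xanthones. The carbonyl may stay too unreactive, or ring B may migrate. The fallback uses known chemistry in the Dakin manifold. It sets out from 18: MOMCl (1.05 equiv), i-Pr2NEt, CH2Cl2, 0 °C masks the less hindered 3-OH (1-OH is chelated, 6-OH is flanked by prenyl and the pyran oxygen) to give the 3-O-methoxymethyl ether of 18 F1. Classical Dakin oxidation (30% H2O2, NaHCO3, THF/H2O, rt) then follows the textbook rule that the aryl ring carrying the ionised para-hydroxyl migrates. That ring is now ring A (6-O−), since ring B has no ionised ortho or para oxygen, and the product is the mono-MOM ether of 21 F2. HCl/MeOH at rt removes the MOM group and the route is rejoined at 21.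

Step 9 (thermal triple rearrangement). The main risk is partial delivery of the ring-B prenyl group to C2 instead of C4. The fallback is a blocking-group approach and sets out from 16: N-iodosuccinimide (1.0 equiv), MeCN, 0 °C iodinates the position ortho to the chelated 1-OH to give the 2-iodo derivative of 16 F3. Thermolysis as in step 9 can then place the ring-B prenyl only on C4 and gives the 2-iodo derivative of 18 F4. Pd(OAc)2/PPh3, HCO2H, Et3N, DMF, 60 °C removes the iodine and the route is rejoined at 18.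

Step 6 (selective 3,6-bis-etherification of a tetraphenol). The risk is competing alkylation of 7-OH. The fallback differentiates the hydroxyls by acylation and sets out from 12: Ac2O, pyridine, DMAP gives norathyriol tetraacetate F5. PhSH, imidazole, NMP, 0 °C cleaves only the two acetates para to the carbonyl and gives 1,7-di-O-acetylnorathyriol F6. Etherification with 13 under the step 6 conditions gives the 1,7-di-O-acetyl derivative of 14 F7. K2CO3, MeOH, 0 °C removes the acetates and the route is rejoined at 14.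

**Further compounds**
F1 | step 10 | 3-O-methoxymethyl ether of 18 | O=C1c2c3C=CC(C)(C)Oc3c(O)c(CC=C(C)C)c2Oc2c(CC=C(C)C)c(OCOC)cc(O)c12
F2 | step 10 | mono-MOM ether of 21 (MOM on the ring-B hydroxyl para to the lactone carbonyl) | O=C1Oc2c3C=CC(C)(C)Oc3c(O)c(CC=C(C)C)c2Oc2c(CC=C(C)C)c(OCOC)cc(O)c12
F3 | step 9 | 2-iodo derivative of 16 | O=C1c2cc(OC(C)(C)C#C)c(OC(C)(C)C=C)cc2Oc2cc(OC(C)(C)C=C)c(I)c(O)c12
F4 | step 9 | 2-iodo derivative of 18 | O=C1c2c3C=CC(C)(C)Oc3c(O)c(CC=C(C)C)c2Oc2c(CC=C(C)C)c(O)c(I)c(O)c12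
F5 | step 6 | norathyriol tetraacetate | O=C1c2cc(OC(C)=O)c(OC(C)=O)cc2Oc2cc(OC(C)=O)cc(OC(C)=O)c12
F6 | step 6 | 1,7-di-O-acetylnorathyriol | O=C1c2cc(OC(C)=O)c(O)cc2Oc2cc(O)cc(OC(C)=O)c12
F7 | step 6 | 1,7-di-O-acetyl derivative of 14 | O=C1c2cc(OC(C)=O)c(OC(C)(C)C#C)cc2Oc2cc(OC(C)(C)C#C)cc(OC(C)=O)c12
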